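Late in the west run the two substrates stopped moving: at 25.0 h right-handed stood at 34.1 % and left-handed at 11.6 %, so 54.3 % of the racemate had gone from solution.

- west: left-handed substrate 0.020 M; right-handed substrate 0.020 M; partner 1.1 equiv; free catalyst 10 mol%; run made earlier
- flask: left-handed substrate 0.020 M; partner 1.10 equiv; free catalyst 5 mol%; right-handed substrate 0.020 M; time 10 d

west run (percent of the left-handed substrate and right-handed substrate together charged)

| time / h | right-handed substrate / % | left-handed substrate / % |
|---|---|---|
| 4.00 | 38.6 | 24.4 |
| 8.00 | 35.1 | 16.4 |
| 12.0 | 33.8 | 13.0 |
| 15.0 | 34.8 | 12.5 |
| 20.0 | 33.3 | 12.0 |
| 25.0 | 34.1 | 11.6 |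

(standard deviation of a reading: 0.5 percentage points)

- free catalyst is single-handed; left-handed substrate and right-handed substrate are mirror images of each other, charged as a racemate, each of them at the stated concentration
- the numbers in the tables scatter with a standard deviation of 0.5 percentage points
- on the list of suspects stand: partner + catalyst intermediate B -> free catalyst + right-handed product; free catalyst + right-handed substrate <-> catalyst intermediate B; free catalyst + left-handed substrate <-> catalyst intermediate A; free catalyst <-> dormant form; partner + catalyst intermediate A -> free catalyst + left-handed product; partner -> decomposed reagent
- no earlier run changes the charge of free catalyst; that part of a forecast is a guess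

- whether the excess of right-handed substrate over left-handed substrate among what is left of the two reaches 95 % by 10 d (yes / no)
- the highest excess of right-handed substrate over left-handed substrate among what is left of the two up to 10 d

I folded the charge into one number, the cover: partner charged over both substrates charged together, the share of the racemate the partner can pay for. In the west run and the flask alike it is 0.550, about what the west run lost, so I took the partner as limiting reagent. The west run also gave a tilt, excess gained per share gone:

tilt = (right-handed − left-handed) / gone = 0.414
excess = tilt × c / (1 − c), where c is the share gone

With c equal to the cover and the tilt held at its west reading, the excess is 50.6 %. But one number was not enough. Catalyst holds substrate without partner, and decomposition takes partner. I guessed that half the west catalyst was bound, 2.50 % of the racemate, which makes the west decomposition 3.20 %. The flask has half the catalyst, so I halved the first and doubled the second: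

c = 49.9 %, excess = 41.2 %

That is below 95 %. The forecast also said no, but gave 32 %, lower than my figure, holding that “the partner must be running out, mostly through decomposition”.

The flask gave no and 44.2 %.

    partner + catalyst intermediate B → free catalyst + right-handed product (k = 169 M⁻¹ h⁻¹)
    free catalyst + right-handed substrate ⇌ catalyst intermediate B (K = 38.0 M⁻¹, k = 2340 M⁻¹ h⁻¹)
    free catalyst + left-handed substrate ⇌ catalyst intermediate A (K = 150 M⁻¹, k = 372 M⁻¹ h⁻¹)
    free catalyst ⇌ dormant form (K = 0.525, k = 0.711 h⁻¹)
    partner + catalyst intermediate A → free catalyst + left-handed product (k = 352 M⁻¹ h⁻¹)
    partner → decomposed reagent (k = 0.0137 h⁻¹)

The flask lost 50.9 % of its substrates, under the cover, and its partner ended at 0 %. At 0.207 d the partner's half-life by its step with catalyst intermediate A was 0.32 d, shorter than the 2.11 d by decomposition.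

For a neighbour flask with 12 mol% of free catalyst and the other charges and the time of the flask, the same cover and correction give c = 55.3 % and excess 51.3 %. The computed top there is 49.3 %.

(The earlier runs and the new flask come from a simulation for substances that don't exist; the scatter is artificial.)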